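(The constants used here are made up; the flask was simulated.)

In the flask, solid substrate, starting material and target sum to the charge at every moment, and the by-product stands equal to the target.

solid substrate 10 mM; time 15 min

1. the target standing at 15 min, as a percentage of the solid substrate charged
2. concentration of starting material in solution at 8.0 min, in percent of saturation
3. the change that raises the amount of target at 15 min, in percent of the solid substrate charged most ("none" if none brings more than 2 percentage points) (noon / dusk / none)
4. amount of target at 15 min, in percent of the solid substrate charged, after dusk

Noon doubles the dissolution coefficient; dusk doubles the solubility.

For the next shift: the reaction is the rate-limiting step, 6.17 × 10⁻⁴ /s against 0.0188 /s for dissolving. Past the first minutes, with the way back left out, dissolving and the reaction balance while solid stands, which puts starting material near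

k(dissolving) / (k(dissolving) + k(reaction)) = 96.8% of saturation,

and saturation is 50.0% of the charge. Against that level the target climbs to its ceiling, the share of the charge at which the reaction balances over a saturated solution:

ceiling = √(equilibrium constant × solubility) / charge = 44.1%

Since 94.1% of the charge is below the whole, solid is still there at the ceiling. The rise time is ceiling / starting slope = 23.8 min, after a lag of 0.887 min:

reached = tanh((time − lag) / rise time) = 53.2%

target = ceiling × reached = 23.4%

At dusk, saturation is 100% of the charge, so starting material falls as target forms. The balance then gives a ceiling of 45.9%, a rise time of 12.4 min, reached 81.4%, and target 37.3%.

Dusk gains 14 percentage points. Noon shortens the lag, worth 0.82 points at the starting slope, less than the 2 points that counts, and lifts the held level to 98.4% of saturation, which this reckoning leaves uncounted; leave the stirring alone. Choice: dusk.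

The forecast says 22.9%, 97.1%, dusk and 34.8%, the last below this reckoning; its ground for the undoubled flask is that “the starting material sits just under saturation while solid remains”.

The simulation gives 22.9%, 97.0%, dusk (noon 0.86 points, dusk 12 points) and 34.8%.

    starting material ⇌ target + by-product (K1 = 0.00389 M, k1 = 6.17 × 10⁻⁴ /s)
    solid substrate ⇌ starting material, rate k2*(cs2 - [starting material]) while solid is left; crystals form when [starting material] > cs2 (cs2 = 5.0 mM, k2 = 0.0188 /s)

In the flask, half the dissolving turnover is done by 1.10 min and half the reaction's by 7.39 min, and by 150 min the target stands at 44.1% against the ceiling of 44.1%. With 17 mM charged, rise time and lag stay as they are and the ceiling becomes 25.9%, so the reckoning gives 13.8%; the neighbour computes to 13.5%.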